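**Plan**
- Cuts, in retrosynthetic order: the two palmitate C–O bonds; C11=C12 (C25 phosphonium salt of the ε half + C15 epoxy aldehyde); C11'=C12' (C15 ε salt + C10 dialdehyde); C9'–C10' (vinyl addition to a C13 ketone); in the cyclohexene ring the C1'–C6' bond; in the epoxy half C7=C8 and the oxirane.
- Enabling feature: in the cyclohexene (ε) ring the quaternary gem-dimethyl carbon C1' is bonded to the stereocentre C6', and the ring alkene C4'=C5' lies where a C5' cation sheds H4'. The ring is therefore the product of an acid cyclisation of an acyclic dienone that ends in an isopropenyl group.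
- Forward order: the acyclic C13 chain is built from (R)-epichlorohydrin, the cyclohexene ring is closed by acid, and the chain grows C13 → C15 → C25. The second six-membered ring comes ready-made from actinol, receives the oxirane and is extended to a C15 aldehyde. The halves are joined at C11=C12 and both hydroxyls are acylated last.
- Stereochemistry: C3' from (R)-epichlorohydrin; C6' relayed from C3' through the chair of the cyclisation; C3 from (4R,6R)-actinol; C5/C6 from Sharpless epoxidation with D-(−)-diethyl tartrate. E alkenes come from syn carboalumination, stabilised ylides and phosphonates, and thermal equilibration.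

Key step: step 8

Remark: positions follow carotenoid numbering (primes = ε half); actinol 21, dialdehyde 16 and phosphonate 29 are taken as purchased, and olefination products are named as the all-E isomers reached after the stated equilibration or removal of minor Z isomers.

**Route**

Step 1
Reactants: 1 (R)-epichlorohydrin; 2 isopropenylmagnesium bromide
Product: 3 (2R)-1-chloro-4-methylpent-4-en-2-ol
Conditions: CuI (10 mol%), THF, −40 → −20 °C; aq. NH4Cl
Reagents that add atoms: none
Why: Copper-catalysed Grignard opening of the epoxide (SN2 at the unsubstituted CH2) is standard for epichlorohydrin and leaves the C–Cl bond and the stereocentre untouched.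

Step 2
Reactants: 3 (2R)-1-chloro-4-methylpent-4-en-2-ol
Product: 4 (2R)-2-(2-methylprop-2-en-1-yl)oxirane
Conditions: powdered NaOH, Et2O, 0 °C → rt
Reagents that add atoms: none
Why: Intramolecular Williamson etherification of the chlorohydrin closes the new oxirane without breaking the C–O bond at the stereocentre, so the configuration is kept.

Step 3
Reactants: 4 (2R)-2-(2-methylprop-2-en-1-yl)oxirane
Product: 5 (4R)-6-methylhept-6-en-1-yn-4-ol
Conditions: lithium acetylide–ethylenediamine complex, DMSO, 0 °C → rt; H2O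
Reagents that add atoms: lithium acetylide–ethylenediamine complex, [Li+].[C-]#C.NCCN
Why: SN2 opening of a terminal epoxide by an acetylide at the CH2 carbon should give the homopropargylic alcohol with the stereocentre untouched.

Step 4
Reactants: 5 (4R)-6-methylhept-6-en-1-yn-4-ol
Product: 7 (2E,5R)-3,7-dimethylocta-2,7-diene-1,5-diol, via alkenyldimethylalane 6 (not isolated)
Conditions: Me3Al (3 equiv), Cp2ZrCl2 (25 mol%), CH2Cl2, 0 °C → rt; volatiles removed; n-BuLi, THF, −78 °C; (CH2O)n, → rt; aq. Rochelle salt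
Reagents that add atoms: trimethylaluminium, C[Al](C)C; paraformaldehyde (as formaldehyde), C=O
Why: Negishi zirconium-catalysed carboalumination adds methyl and aluminium syn across the terminal alkyne (methyl to the internal carbon) and the derived aluminate attacks formaldehyde with retention, so the E allylic alcohol should form while the 1,1-disubstituted alkene stays inert.

Step 5
Reactants: 7 (2E,5R)-3,7-dimethylocta-2,7-diene-1,5-diol
Product: 8 (2E,5R)-5-hydroxy-3,7-dimethylocta-2,7-dienal
Conditions: activated MnO2 (excess), CH2Cl2, rt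
Reagents that add atoms: none
Why: Chemoselective allylic oxidation with MnO2 should convert only the primary allylic alcohol and leave the saturated secondary carbinol and the alkene geometry alone.

Step 6
Reactants: 8 (2E,5R)-5-hydroxy-3,7-dimethylocta-2,7-dienal; 9 1-(triphenylphosphoranylidene)propan-2-one
Product: 10 (3E,5E,8R)-8-hydroxy-6,10-dimethylundeca-3,5,10-trien-2-one
Conditions: toluene, 80 °C
Reagents that add atoms: none
Why: Wittig olefination with a ketone-stabilised ylide is E-selective and needs no base, so the enal geometry and the free carbinol should survive.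

Step 7
Reactants: 10 (3E,5E,8R)-8-hydroxy-6,10-dimethylundeca-3,5,10-trien-2-one
Product: 11 (3E,5E,8R)-6,10-dimethyl-2-oxoundeca-3,5,10-trien-8-yl acetate
Conditions: Ac2O, pyridine, DMAP (cat.), CH2Cl2, 0 °C → rt
Reagents that add atoms: acetic anhydride, CC(=O)OC(C)=O
Why: DMAP-catalysed acylation of a secondary alcohol is routine and installs the weakly donating ester wanted for the ring closure.

Step 8
Reactants: 11 (3E,5E,8R)-6,10-dimethyl-2-oxoundeca-3,5,10-trien-8-yl acetate
Product: 12 (3R,6R)-3-acetoxy-α-ionone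
Conditions: 85% H3PO4, toluene, 20–25 °C, vigorous stirring, short contact time; poured into ice-cold aq. NaHCO3
Reagents that add atoms: none
Why: Protonation of the isopropenyl group gives the tertiary C1' cation, the C5'=C6' alkene (C5=C6 of the dienone) attacks it through C6' to make the C1'–C6' bond, and the tertiary C5' cation then loses H4' to leave the C4'=C5' alkene. The closest known reaction is the phosphoric acid cyclisation of pseudoionone to α-ionone, which runs through the same cation, the same bond and the same kinetic proton loss. The cyclohexene ring closes 6-endo-trig through a chair. The new C6' stereocentre is controlled by the C3' acetate of the substrate: in the chair the acetoxy group lies equatorial (axial it would meet a methyl of C1' in a 1,3-diaxial clash) and the enone arm on the E alkene, or on the lower-lying arrangement if the acid equilibrates the alkene, also lies equatorial, which gives the trans (3'R,6'R) ring. The step needs proton loss toward C4' in preference to C6' or the methyl group, and an intact C3' ester; the first is the kinetic result of this acid at short contact, and the second rests on the acetyl group, whose oxygen is too poor a donor to drive retro-Prins cleavage and whose capture of the cation as a dioxanylium ion is reversible in this medium, together with a quench before the allylic ester ionises.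

Step 9
Reactants: 12 (3R,6R)-3-acetoxy-α-ionone; 13 vinylmagnesium bromide
Product: 14 (1R,4R)-4-[(1E)-3-hydroxy-3-methylpenta-1,4-dien-1-yl]-3,5,5-trimethylcyclohex-2-en-1-ol (both epimers at the new carbinol carbon)
Conditions: 13 (3.5 equiv), THF, −40 → 0 °C; aq. NH4Cl
Reagents that add atoms: none
Why: Grignard 1,2-addition to the enone carbonyl, with the excess reagent cleaving the acetate by double addition, should give the diol; the new carbinol centre forms as both epimers, which is harmless because it becomes sp2 in step 10.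

Step 10
Reactants: 14 (1R,4R)-4-[(1E)-3-hydroxy-3-methylpenta-1,4-dien-1-yl]-3,5,5-trimethylcyclohex-2-en-1-ol
Product: 15 [(2E,4E)-5-[(1R,4R)-4-hydroxy-2,6,6-trimethylcyclohex-2-en-1-yl]-3-methylpenta-2,4-dien-1-yl]triphenylphosphonium bromide
Conditions: PPh3·HBr (1.05 equiv), MeOH, 0 °C → rt, dark
Reagents that add atoms: triphenylphosphine hydrobromide, Br.P(c1ccccc1)(c1ccccc1)c1ccccc1
Why: Acid-promoted SN1' substitution with allylic transposition: the tertiary bis-allylic carbinol ionises far more readily than the ring carbinol, and PPh3 traps the pentadienyl cation at its unhindered terminus to give the conjugated (2E,4E) salt, the usual way from vinyl carbinols to C15 Wittig salts.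

Step 11
Reactants: 15 the C15 phosphonium bromide; 16 (2E,4E,6E)-2,7-dimethylocta-2,4,6-trienedial
Product: 18 (3R,6R)-3-hydroxy-12'-apo-ε-caroten-12'-al, via C15 ylide 17 (not isolated)
Conditions: NaOMe (1.1 equiv), 16 (2 equiv), CH2Cl2/MeOH, 0 °C → rt; then heptane, 80 °C (Z → E)
Reagents that add atoms: none
Why: Wittig olefination; the excess of the symmetrical dialdehyde and the lower electrophilicity of the vinylogous product aldehyde should hold the reaction at mono-olefination, and the hindered Z isomer of the new C11'=C12' bond equilibrates thermally to E.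

Step 12
Reactants: 18 (3R,6R)-3-hydroxy-12'-apo-ε-caroten-12'-al
Product: 19 (2E,4E,6E,8E,10E,12E)-13-[(1R,4R)-4-hydroxy-2,6,6-trimethylcyclohex-2-en-1-yl]-2,7,11-trimethyltrideca-2,4,6,8,10,12-hexaen-1-ol
Conditions: NaBH4, EtOH/THF, 0 °C
Reagents that add atoms: none
Why: Borohydride 1,2-reduction of the polyenal gives the primary allylic alcohol without touching the polyene.

Step 13
Reactants: 19 the C25 diol
Product: 20 [(2E,4E,6E,8E,10E,12E)-13-[(1R,4R)-4-hydroxy-2,6,6-trimethylcyclohex-2-en-1-yl]-2,7,11-trimethyltrideca-2,4,6,8,10,12-hexaen-1-yl]triphenylphosphonium bromide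
Conditions: PPh3·HBr (1.05 equiv), MeOH/CH2Cl2, 0 °C → rt, dark
Reagents that add atoms: triphenylphosphine hydrobromide, Br.P(c1ccccc1)(c1ccccc1)c1ccccc1
Why: SN1 substitution of the polyenylic primary carbinol by PPh3 under mild acid is the standard entry to carotenoid Wittig salts, and the much less ionisable ring carbinol should stay untouched.

Step 14
Reactants: 21 (4R,6R)-4-hydroxy-2,2,6-trimethylcyclohexan-1-one (actinol)
Product: 22 (4R,6R)-4-[(tert-butyldimethylsilyl)oxy]-2,2,6-trimethylcyclohexan-1-one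
Conditions: TBSCl, imidazole, DMF, rt
Reagents that add atoms: tert-butyldimethylsilyl chloride, CC(C)(C)[Si](C)(C)Cl
Why: Imidazole-promoted silylation of a secondary alcohol protects the future C3 hydroxyl against the strong base and hydride steps that follow.

Step 15
Reactants: 22 the silyl ether of actinol
Product: 24 (4R)-4-[(tert-butyldimethylsilyl)oxy]-2,6,6-trimethylcyclohex-1-en-1-yl trifluoromethanesulfonate, via potassium enolate 23 (not isolated)
Conditions: KHMDS, THF, −78 °C; PhNTf2, −78 → 0 °C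
Reagents that add atoms: N-phenylbis(trifluoromethanesulfonimide), O=S(=O)(N(c1ccccc1)S(=O)(=O)C(F)(F)F)C(F)(F)F
Why: Enolate O-triflation; the ketone can enolise only toward the methyl-bearing carbon because the other α-carbon is quaternary, so a single enol triflate should form and the silyloxy stereocentre is untouched.

Step 16
Reactants: 24 the enol triflate
Product: 25 methyl (4R)-4-[(tert-butyldimethylsilyl)oxy]-2,6,6-trimethylcyclohex-1-ene-1-carboxylate
Conditions: Pd(OAc)2 (5 mol%), PPh3 (10 mol%), CO (1 atm), MeOH, Et3N, DMF, 60 °C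
Reagents that add atoms: carbon monoxide, [C-]#[O+]; methanol, CO
Why: Palladium-catalysed alkoxycarbonylation of an enol triflate installs the C7 carbon as an ester on the tetrasubstituted alkene.

Step 17
Reactants: 25 the methyl ester
Product: 26 [(4R)-4-[(tert-butyldimethylsilyl)oxy]-2,6,6-trimethylcyclohex-1-en-1-yl]methanol
Conditions: DIBAL-H (2.5 equiv), CH2Cl2, −78 → 0 °C; aq. Rochelle salt
Reagents that add atoms: none
Why: DIBAL-H reduces the unsaturated ester in 1,2 fashion to the allylic alcohol needed to direct the epoxidation.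

Step 18
Reactants: 26 the allylic alcohol
Product: 27 [(1R,4S,6R)-4-[(tert-butyldimethylsilyl)oxy]-2,2,6-trimethyl-7-oxabicyclo[4.1.0]heptan-1-yl]methanol
Conditions: Ti(OiPr)4 (20 mol%), D-(−)-diethyl tartrate (25 mol%), t-BuOOH (anhydrous, in decane), 4 Å molecular sieves, CH2Cl2, −20 °C
Reagents that add atoms: tert-butyl hydroperoxide, CC(C)(C)OO
Why: Sharpless asymmetric epoxidation; with D-(−)-diethyl tartrate the titanium-bound peroxide should be delivered to the alkene face anti to the silyloxy group, which sets C5 (R) and C6 (S) of the carotenoid by reagent control.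

Step 19
Reactants: 27 the epoxy alcohol
Product: 28 (1S,4S,6R)-4-[(tert-butyldimethylsilyl)oxy]-2,2,6-trimethyl-7-oxabicyclo[4.1.0]heptane-1-carbaldehyde
Conditions: n-Pr4N[RuO4] (5 mol%), NMO, 4 Å molecular sieves, CH2Cl2, rt
Reagents that add atoms: none
Why: Ley–Griffith oxidation is neutral, so the oxirane should survive, and the aldehyde has no α-hydrogen and cannot epimerise.

Step 20
Reactants: 28 the epoxy aldehyde; 29 diethyl [(2E)-3-cyano-2-methylprop-2-en-1-yl]phosphonate
Product: 31 (2E,4E)-5-[(1S,4S,6R)-4-[(tert-butyldimethylsilyl)oxy]-2,2,6-trimethyl-7-oxabicyclo[4.1.0]heptan-1-yl]-3-methylpenta-2,4-dienenitrile, via phosphonate carbanion 30 (not isolated)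
Conditions: NaH, THF, 0 °C; then 28, 0 °C → rt; chromatography
Reagents that add atoms: none
Why: Horner–Wadsworth–Emmons olefination should form the new C7=C8 bond E and bring in C8–C11 with the C9 methyl, any minor 9Z isomer being removed by chromatography.

Step 21
Reactants: 31 the silylated C15 nitrile
Product: 32 (2E,4E)-5-[(1S,4S,6R)-4-hydroxy-2,2,6-trimethyl-7-oxabicyclo[4.1.0]heptan-1-yl]-3-methylpenta-2,4-dienenitrile
Conditions: n-Bu4NF, THF, 0 °C → rt
Reagents that add atoms: none
Why: Fluoride-induced desilylation frees the C3 hydroxyl at a robust stage, without acid that would open the oxirane.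

Step 22
Reactants: 32 the hydroxy C15 nitrile
Product: 34 (2E,4E)-5-[(1S,4S,6R)-4-hydroxy-2,2,6-trimethyl-7-oxabicyclo[4.1.0]heptan-1-yl]-3-methylpenta-2,4-dienal, via iminoalane 33 (not isolated)
Conditions: DIBAL-H (2.5 equiv), CH2Cl2, −78 → −40 °C; moist SiO2, 0 °C
Reagents that add atoms: water, O
Why: DIBAL-H adds once to the nitrile and the aluminated aldimine is hydrolysed on neutral wet silica, which should spare the acid-labile vinyl oxirane.

Step 23
Reactants: 20 the C25 phosphonium bromide; 34 the C15 epoxy aldehyde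
Product: 36 (3S,5R,6S,3'R,6'R)-5,6-epoxy-5,6-dihydro-β,ε-carotene-3,3'-diol (lutein 5,6-epoxide), via C25 ylide 35 (not isolated)
Conditions: NaOMe (1.2 equiv), CH2Cl2/MeOH, 0 °C → rt, argon, dark; then EtOH, 70 °C (Z → E); crystallisation
Reagents that add atoms: none
Why: Wittig olefination joins the halves at C11=C12 under mild base that should leave the oxirane, the free hydroxyls and C6' alone, and the hindered Z isomer of the new bond equilibrates thermally to all-E.

Step 24
Reactants: 36 lutein 5,6-epoxide; 37 hexadecanoyl chloride (palmitoyl chloride)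
Product: 38 (3S,5R,6S,3'R,6'R)-5,6-epoxy-5,6-dihydro-β,ε-carotene-3,3'-diyl dihexadecanoate
Conditions: 37 (3 equiv), pyridine, DMAP (cat.), CH2Cl2, 0 °C → rt, argon, dark
Reagents that add atoms: none
Why: DMAP-catalysed acylation of both secondary alcohols in a pyridine-buffered medium should not rearrange the oxirane and touches no stereocentre.

**Compound list**

1 | (R)-epichlorohydrin, (2R)-2-(chloromethyl)oxirane | ClC[C@H]1CO1 | starting material
2 | isopropenylmagnesium bromide | CC(=C)[Mg]Br | starting material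
3 | (2R)-1-chloro-4-methylpent-4-en-2-ol | ClC[C@H](O)CC(C)=C | intermediate
4 | (2R)-2-(2-methylprop-2-en-1-yl)oxirane | CC(=C)C[C@@H]1CO1 | intermediate
5 | (4R)-6-methylhept-6-en-1-yn-4-ol | C#CC[C@H](O)CC(C)=C | intermediate
6 | dimethyl[(1E,4R)-4-[(dimethylalumanyl)oxy]-2,6-dimethylhepta-1,6-dien-1-yl]alumane | C[Al](C)/C=C(C)/C[C@H](O[Al](C)C)CC(C)=C | intermediate (not isolated)
7 | (2E,5R)-3,7-dimethylocta-2,7-diene-1,5-diol | OC/C=C(C)/C[C@H](O)CC(C)=C | intermediate
8 | (2E,5R)-5-hydroxy-3,7-dimethylocta-2,7-dienal | O=C/C=C(C)/C[C@H](O)CC(C)=C | intermediate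
9 | 1-(triphenylphosphoranylidene)propan-2-one | CC(=O)C=P(c1ccccc1)(c1ccccc1)c1ccccc1 | starting material
10 | (3E,5E,8R)-8-hydroxy-6,10-dimethylundeca-3,5,10-trien-2-one | CC(=O)/C=C/C=C(C)/C[C@H](O)CC(C)=C | intermediate
11 | (3E,5E,8R)-6,10-dimethyl-2-oxoundeca-3,5,10-trien-8-yl acetate | CC(=O)/C=C/C=C(C)/C[C@H](OC(C)=O)CC(C)=C | intermediate
12 | (3R,6R)-3-acetoxy-α-ionone, (1R,4R)-3,5,5-trimethyl-4-[(1E)-3-oxobut-1-en-1-yl]cyclohex-2-en-1-yl acetate | CC(=O)/C=C/[C@H]1C(C)=C[C@H](OC(C)=O)CC1(C)C | intermediate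
13 | vinylmagnesium bromide | C=C[Mg]Br | starting material
14 | (1R,4R)-4-[(1E)-3-hydroxy-3-methylpenta-1,4-dien-1-yl]-3,5,5-trimethylcyclohex-2-en-1-ol, both epimers at the side-chain carbinol | C=CC(C)(O)/C=C/[C@H]1C(C)=C[C@H](O)CC1(C)C | intermediate
15 | [(2E,4E)-5-[(1R,4R)-4-hydroxy-2,6,6-trimethylcyclohex-2-en-1-yl]-3-methylpenta-2,4-dien-1-yl]triphenylphosphonium bromide | c1ccccc1[P+](c1ccccc1)(c1ccccc1)C/C=C(C)/C=C/[C@H]1C(C)=C[C@H](O)CC1(C)C.[Br-] | intermediate
16 | (2E,4E,6E)-2,7-dimethylocta-2,4,6-trienedial | O=C/C(C)=C/C=C/C=C(C)/C=O | starting material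
17 | C15 ylide, [(2E,4E)-5-[(1R,4R)-4-hydroxy-2,6,6-trimethylcyclohex-2-en-1-yl]-3-methylpenta-2,4-dien-1-ylidene]triphenylphosphorane | c1ccccc1P(c1ccccc1)(c1ccccc1)=C/C=C(C)/C=C/[C@H]1C(C)=C[C@H](O)CC1(C)C | intermediate (not isolated)
18 | (3R,6R)-3-hydroxy-12'-apo-ε-caroten-12'-al, (2E,4E,6E,8E,10E,12E)-13-[(1R,4R)-4-hydroxy-2,6,6-trimethylcyclohex-2-en-1-yl]-2,7,11-trimethyltrideca-2,4,6,8,10,12-hexaenal | O=C/C(C)=C/C=C/C=C(C)/C=C/C=C(C)/C=C/[C@H]1C(C)=C[C@H](O)CC1(C)C | intermediate
19 | (2E,4E,6E,8E,10E,12E)-13-[(1R,4R)-4-hydroxy-2,6,6-trimethylcyclohex-2-en-1-yl]-2,7,11-trimethyltrideca-2,4,6,8,10,12-hexaen-1-ol | OC/C(C)=C/C=C/C=C(C)/C=C/C=C(C)/C=C/[C@H]1C(C)=C[C@H](O)CC1(C)C | intermediate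
20 | [(2E,4E,6E,8E,10E,12E)-13-[(1R,4R)-4-hydroxy-2,6,6-trimethylcyclohex-2-en-1-yl]-2,7,11-trimethyltrideca-2,4,6,8,10,12-hexaen-1-yl]triphenylphosphonium bromide | c1ccccc1[P+](c1ccccc1)(c1ccccc1)C/C(C)=C/C=C/C=C(C)/C=C/C=C(C)/C=C/[C@H]1C(C)=C[C@H](O)CC1(C)C.[Br-] | intermediate
21 | (4R,6R)-4-hydroxy-2,2,6-trimethylcyclohexan-1-one (actinol) | O=C1C(C)(C)C[C@H](O)C[C@H]1C | starting material
22 | (4R,6R)-4-[(tert-butyldimethylsilyl)oxy]-2,2,6-trimethylcyclohexan-1-one | O=C1C(C)(C)C[C@H](O[Si](C)(C)C(C)(C)C)C[C@H]1C | intermediate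
23 | potassium (4R)-4-[(tert-butyldimethylsilyl)oxy]-2,6,6-trimethylcyclohex-1-en-1-olate | [K+].[O-]C1=C(C)C[C@@H](O[Si](C)(C)C(C)(C)C)CC1(C)C | intermediate (not isolated)
24 | (4R)-4-[(tert-butyldimethylsilyl)oxy]-2,6,6-trimethylcyclohex-1-en-1-yl trifluoromethanesulfonate | FC(F)(F)S(=O)(=O)OC1=C(C)C[C@@H](O[Si](C)(C)C(C)(C)C)CC1(C)C | intermediate
25 | methyl (4R)-4-[(tert-butyldimethylsilyl)oxy]-2,6,6-trimethylcyclohex-1-ene-1-carboxylate | COC(=O)C1=C(C)C[C@@H](O[Si](C)(C)C(C)(C)C)CC1(C)C | intermediate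
26 | [(4R)-4-[(tert-butyldimethylsilyl)oxy]-2,6,6-trimethylcyclohex-1-en-1-yl]methanol | OCC1=C(C)C[C@@H](O[Si](C)(C)C(C)(C)C)CC1(C)C | intermediate
27 | [(1R,4S,6R)-4-[(tert-butyldimethylsilyl)oxy]-2,2,6-trimethyl-7-oxabicyclo[4.1.0]heptan-1-yl]methanol | CC(C)(C)[Si](C)(C)O[C@H]1CC(C)(C)[C@]2(CO)O[C@]2(C)C1 | intermediate
28 | (1S,4S,6R)-4-[(tert-butyldimethylsilyl)oxy]-2,2,6-trimethyl-7-oxabicyclo[4.1.0]heptane-1-carbaldehyde | CC(C)(C)[Si](C)(C)O[C@H]1CC(C)(C)[C@]2(C=O)O[C@]2(C)C1 | intermediate
29 | diethyl [(2E)-3-cyano-2-methylprop-2-en-1-yl]phosphonate | CCOP(=O)(OCC)C/C(C)=C/C#N | starting material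
30 | sodium salt of the carbanion of 29 | [Na+].CCOP(=O)(OCC)[CH-]/C(C)=C/C#N | intermediate (not isolated)
31 | (2E,4E)-5-[(1S,4S,6R)-4-[(tert-butyldimethylsilyl)oxy]-2,2,6-trimethyl-7-oxabicyclo[4.1.0]heptan-1-yl]-3-methylpenta-2,4-dienenitrile | CC(C)(C)[Si](C)(C)O[C@H]1CC(C)(C)[C@]2(/C=C/C(C)=C/C#N)O[C@]2(C)C1 | intermediate
32 | (2E,4E)-5-[(1S,4S,6R)-4-hydroxy-2,2,6-trimethyl-7-oxabicyclo[4.1.0]heptan-1-yl]-3-methylpenta-2,4-dienenitrile | O[C@H]1CC(C)(C)[C@]2(/C=C/C(C)=C/C#N)O[C@]2(C)C1 | intermediate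
33 | N,O-bis(diisobutylalumanyl) aldimine of 34 | CC(C)C[Al](CC(C)C)O[C@H]1CC(C)(C)[C@]2(/C=C/C(C)=C/C=N[Al](CC(C)C)CC(C)C)O[C@]2(C)C1 | intermediate (not isolated)
34 | (2E,4E)-5-[(1S,4S,6R)-4-hydroxy-2,2,6-trimethyl-7-oxabicyclo[4.1.0]heptan-1-yl]-3-methylpenta-2,4-dienal | O[C@H]1CC(C)(C)[C@]2(/C=C/C(C)=C/C=O)O[C@]2(C)C1 | intermediate
35 | C25 ylide, the triphenylphosphorane derived from 20 | c1ccccc1P(c1ccccc1)(c1ccccc1)=C/C(C)=C/C=C/C=C(C)/C=C/C=C(C)/C=C/[C@H]1C(C)=C[C@H](O)CC1(C)C | intermediate (not isolated)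
36 | (3S,5R,6S,3'R,6'R)-5,6-epoxy-5,6-dihydro-β,ε-carotene-3,3'-diol (lutein 5,6-epoxide) | O[C@H]1CC(C)(C)[C@]2(/C=C/C(C)=C/C=C/C(C)=C/C=C/C=C(C)/C=C/C=C(C)/C=C/[C@H]3C(C)=C[C@H](O)CC3(C)C)O[C@]2(C)C1 | intermediate
37 | hexadecanoyl chloride (palmitoyl chloride) | CCCCCCCCCCCCCCCC(=O)Cl | starting material
38 | (3S,5R,6S,3'R,6'R)-5,6-epoxy-5,6-dihydro-β,ε-carotene-3,3'-diyl dihexadecanoate | CCCCCCCCCCCCCCCC(=O)O[C@H]1CC(C)(C)[C@]2(/C=C/C(C)=C/C=C/C(C)=C/C=C/C=C(C)/C=C/C=C(C)/C=C/[C@H]3C(C)=C[C@H](OC(=O)CCCCCCCCCCCCCCC)CC3(C)C)O[C@]2(C)C1 | target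

**Step count and risks**

Total step count: 24. Longest linear sequence: 15 steps (steps 1–13, 23, 24, from (R)-epichlorohydrin); the epoxy branch is steps 14–22.

Steps most likely to fail:

1. Step 8. Attack of the acceptor-deactivated C5=C6 bond on the tertiary cation may be slower than hydrolytic capture of the cation by the neighbouring ester, and once the ring exists the allylic acetate may ionise or the ring alkene may drift into conjugation. The fallback sets out from 8 and comes back at 12; it closes the ring one oxidation level lower, where the attacking alkene is not conjugated to a carbonyl and the known low-temperature superacid cyclisation of geraniol-type substrates applies. Acetylation of 8 (Ac2O, pyridine, DMAP) would give (4R,6E)-2,6-dimethyl-8-oxoocta-1,6-dien-4-yl acetate F1. Luche reduction (NaBH4, CeCl3·7H2O, MeOH, −20 °C) would give (4R,6E)-8-hydroxy-2,6-dimethylocta-1,6-dien-4-yl acetate F2. Cyclisation with FSO3H in 2-nitropropane at −78 °C and a cold amine quench should give, through the same chair, (1R,4R)-4-(hydroxymethyl)-3,5,5-trimethylcyclohex-2-en-1-yl acetate F3. Dess–Martin oxidation would give (1R,4R)-4-formyl-3,5,5-trimethylcyclohex-2-en-1-yl acetate F4, and a base-free Wittig reaction with ylide 9 in hot toluene would rejoin the route at 12.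

2. Step 13. Under the acidic phosphine salt the ring carbinol at C3' may ionise alongside the polyenylic carbinol (epimerisation or loss of water), and the long ylide later made from 20 may suffer proton shifts toward C6'. The fallback sets out from 34, uses salt 15, and comes back at 36; the roles of the halves are exchanged so that no C25 salt is needed. Horner–Wadsworth–Emmons reaction of 34 with 29 (NaH, THF) would give (2E,4E,6E,8E)-9-[(1S,4S,6R)-4-hydroxy-2,2,6-trimethyl-7-oxabicyclo[4.1.0]heptan-1-yl]-3,7-dimethylnona-2,4,6,8-tetraenenitrile F5. DIBAL-H followed by moist SiO2 would give (2E,4E,6E,8E)-9-[(1S,4S,6R)-4-hydroxy-2,2,6-trimethyl-7-oxabicyclo[4.1.0]heptan-1-yl]-3,7-dimethylnona-2,4,6,8-tetraenal F6. A second Horner–Wadsworth–Emmons reaction, with diethyl [(2E)-3-cyanobut-2-en-1-yl]phosphonate, would give (2E,4E,6E,8E,10E,12E)-13-[(1S,4S,6R)-4-hydroxy-2,2,6-trimethyl-7-oxabicyclo[4.1.0]heptan-1-yl]-2,7,11-trimethyltrideca-2,4,6,8,10,12-hexaenenitrile F7. DIBAL-H and moist SiO2 again would give (3S,5R,6S)-5,6-epoxy-3-hydroxy-5,6-dihydro-12'-apo-β-caroten-12'-al F8, and Wittig reaction of F8 with salt 15 (NaOMe, CH2Cl2/MeOH, then thermal equilibration) would form C11'=C12' and give 36.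

3. Step 4. Transfer of the alkenyl group from the aluminate to paraformaldehyde may be incomplete, with protonolysis on work-up to the simple methyl-branched diene. The fallback sets out from 5 and comes back at 7. The same carboalumination is quenched with I2 instead, which would give (4R,6E)-7-iodo-2,6-dimethylhepta-1,6-dien-4-ol F9. Palladium-catalysed methoxycarbonylation (Pd(PPh3)2Cl2, CO, MeOH, Et3N) would give methyl (2E,5R)-5-hydroxy-3,7-dimethylocta-2,7-dienoate F10, and DIBAL-H reduction would deliver 7.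

Further compounds
F1 | step 8 | (4R,6E)-2,6-dimethyl-8-oxoocta-1,6-dien-4-yl acetate | O=C/C=C(C)/C[C@H](OC(C)=O)CC(C)=C
F2 | step 8 | (4R,6E)-8-hydroxy-2,6-dimethylocta-1,6-dien-4-yl acetate | OC/C=C(C)/C[C@H](OC(C)=O)CC(C)=C
F3 | step 8 | (1R,4R)-4-(hydroxymethyl)-3,5,5-trimethylcyclohex-2-en-1-yl acetate | OC[C@H]1C(C)=C[C@H](OC(C)=O)CC1(C)C
F4 | step 8 | (1R,4R)-4-formyl-3,5,5-trimethylcyclohex-2-en-1-yl acetate | O=C[C@H]1C(C)=C[C@H](OC(C)=O)CC1(C)C
F5 | step 13 | (2E,4E,6E,8E)-9-[(1S,4S,6R)-4-hydroxy-2,2,6-trimethyl-7-oxabicyclo[4.1.0]heptan-1-yl]-3,7-dimethylnona-2,4,6,8-tetraenenitrile | O[C@H]1CC(C)(C)[C@]2(/C=C/C(C)=C/C=C/C(C)=C/C#N)O[C@]2(C)C1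
F6 | step 13 | (2E,4E,6E,8E)-9-[(1S,4S,6R)-4-hydroxy-2,2,6-trimethyl-7-oxabicyclo[4.1.0]heptan-1-yl]-3,7-dimethylnona-2,4,6,8-tetraenal | O[C@H]1CC(C)(C)[C@]2(/C=C/C(C)=C/C=C/C(C)=C/C=O)O[C@]2(C)C1
F7 | step 13 | (2E,4E,6E,8E,10E,12E)-13-[(1S,4S,6R)-4-hydroxy-2,2,6-trimethyl-7-oxabicyclo[4.1.0]heptan-1-yl]-2,7,11-trimethyltrideca-2,4,6,8,10,12-hexaenenitrile | O[C@H]1CC(C)(C)[C@]2(/C=C/C(C)=C/C=C/C(C)=C/C=C/C=C(C)/C#N)O[C@]2(C)C1
F8 | step 13 | (3S,5R,6S)-5,6-epoxy-3-hydroxy-5,6-dihydro-12'-apo-β-caroten-12'-al | O[C@H]1CC(C)(C)[C@]2(/C=C/C(C)=C/C=C/C(C)=C/C=C/C=C(C)/C=O)O[C@]2(C)C1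
F9 | step 4 | (4R,6E)-7-iodo-2,6-dimethylhepta-1,6-dien-4-ol | I/C=C(C)/C[C@H](O)CC(C)=C
F10 | step 4 | methyl (2E,5R)-5-hydroxy-3,7-dimethylocta-2,7-dienoate | COC(=O)/C=C(C)/C[C@H](O)CC(C)=C
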